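**Plan**

- Cuts (longipinane numbering: C1 enone carbonyl, C4/C11 bridgeheads, C5/C10 the one-carbon bridges of the cyclobutane, C6 CMe2, C7/C9 ester carbinols): both tiglate C–O bonds; C7–C8 of the cycloheptane, by returning the 7,9-dione to its O-acyl isomer, a seven-membered enol lactone with O in place of C8; C5–C6 (tethered Reformatsky); C4–C10 and C5–C11 of the cyclobutane (ketene–alkene [2+2]); one C–C bond of the acyclic chain (vinylogous aldol).
- Forward: acyclic enyne acid → bicyclo[3.1.1]heptan-6-one (cyclobutane and six-membered ring in one event) → temporary seven-membered enol lactone spanning C5 and C10 → carbocyclic seven-membered ring by closing C7–C8 → trans-diol → tiglates → enone.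
- Stereochemistry: one carbinol centre (the future C1) comes from a catalytic asymmetric vinylogous Mukaiyama aldol. It sets C4, C10 and C11 in the cycloaddition through A1,3 strain and is erased at the end as the ketone. C5 follows from the lactone tether.
- C7 and C9 lie on the local mirror plane of the tricycle, too far from the enone to be biased by it, so both are set by one oxazaborolidine catalyst acting on the 1,3-dione.
- Enabling feature: C6 and C10 are quaternary and sit cis on the cyclobutane, so the C7–C8–C9 unit is a 1,3-dione with C8 as its only enolisable carbon, and its O-acyl isomer has the same ring size. The tether oxygen ends as O9 of the target and the bromoisobutyrate carbonyl as C7.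

Key step: step 12

Remark: (E)-3-methylpent-2-en-4-yn-1-ol is taken as a commercial starting material. Tricyclic compounds carry the longipinane numbering of the target; in bicycles 10, 11 and 13 the bicyclo[3.1.1]heptane locants 1, 2, 3, 4, 5, 6, 7 correspond to C4, C3, C2, C1, C11, C5, C10 of the target.

**Step 1**
Reactants: 1 (E)-3-methylpent-2-en-4-yn-1-ol
Product: 2 (E)-3-methylpent-2-en-4-ynal
Conditions: activated MnO2 (10 equiv), CH2Cl2, 25 °C
Reagents that add atoms: none
Why: Allylic alcohol oxidation with MnO2 should stop at the conjugated aldehyde and leave the terminal alkyne and the (E)-double bond untouched; no stereocentre is formed.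

**Step 2**
Reactants: 3 ethyl 3-methylbut-2-enoate
Product: 4 tert-butyl{[(1Z)-1-ethoxy-3-methylbuta-1,3-dien-1-yl]oxy}dimethylsilane
Conditions: LiN(iPr)2, THF, −78 °C; then TBSCl, DMPU, −78 → 0 °C
Reagents that add atoms: tert-butyl(chloro)dimethylsilane, CC(C)(C)[Si](C)(C)Cl
Why: γ-Deprotonation of the ester and O-silylation of the extended enolate (silyl ketene acetal formation) should give the dienolate for the vinylogous Mukaiyama aldol reaction; the geometry at C1 has no bearing on what follows.

**Step 3**
Reactants: 2 (E)-3-methylpent-2-en-4-ynal; 4 silyl dienol ether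
Product: 5 ethyl (2E,5S,6E)-5-hydroxy-3,7-dimethylnona-2,6-dien-8-ynoate
Conditions: SiCl4 (1.1 equiv), (S,S)-bisphosphoramide [two cyclic phosphoramide P-oxides of (S)-N,N'-dimethyl-1,1'-binaphthyl-2,2'-diamine joined through their N-methylamino groups by a pentane-1,5-diyl chain] (5 mol %), iPr2NEt (10 mol %), CH2Cl2, −78 °C; aq. NaHCO3
Reagents that add atoms: none
Why: In this catalytic enantioselective vinylogous Mukaiyama aldol reaction (Lewis-base activation of SiCl4) the dienolate should attack the conjugated aldehyde through its γ-carbon to give the (2E)-δ-hydroxy ester, the catalyst enantiomer being the one that directs attack to the Si face of the aldehyde so that C5 is S (the antipodal ligand would be taken if the facial sense proved opposite).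

**Step 4**
Reactants: 5 hydroxy ester
Product: 6 ethyl (2E,5S,6E)-5-[(tert-butyldimethylsilyl)oxy]-3,7-dimethylnona-2,6-dien-8-ynoate
Conditions: TBSCl, imidazole, DMF, 25 °C
Reagents that add atoms: tert-butyl(chloro)dimethylsilane, CC(C)(C)[Si](C)(C)Cl
Why: Standard silyl ether formation protects the carbinol that steers the cycloaddition and is oxidised to the C1 ketone at the end.

**Step 5**
Reactants: 6 silyl ether ester
Product: 7 (2E,5S,6E)-5-[(tert-butyldimethylsilyl)oxy]-3,7-dimethylnona-2,6-dien-8-ynoic acid
Conditions: LiOH, THF/MeOH/H2O, 40 °C; then cold 0.5 M HCl to pH 3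
Reagents that add atoms: lithium hydroxide, [Li+].[OH-]
Why: Saponification of the conjugated ethyl ester should leave the secondary silyl ether, the enyne and the C5 stereocentre intact.

**Step 6**
Reactants: 7 dienynoic acid
Product: 10 4-[(tert-butyldimethylsilyl)oxy]-7-ethynyl-7-methyl-2-methylidenebicyclo[3.1.1]heptan-6-one (silyloxy on the side of the C6 carbonyl bridge; ethynyl on the face of C7 turned away from the three-carbon bridge), via acid chloride 8 (not isolated), via vinylketene 9 (not isolated)
Conditions: 1-chloro-N,N,2-trimethylprop-1-en-1-amine (1.2 equiv), CH2Cl2, 0 → 25 °C; then slow addition to Et3N (5 equiv), toluene, 110 °C, 0.005 M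
Reagents that add atoms: none
Why: In this thermal intramolecular ketene–alkene [2+2] cycloaddition (acyclic locants) dehydrochlorination at the 3-methyl group cis to the carbonyl gives the methylene ketene, whose carbonyl carbon bonds to C6 and whose other terminus bonds to the more substituted C7 (crossed mode), the (6E) geometry being retained so that ethynyl ends anti to the three-carbon bridge, while A1,3 strain between the C5 substituents and the 7-methyl group (H in the alkene plane, OTBS turned away from the tether) fixes the face of attack and so sets all three ring stereocentres from the one carbinol centre.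

**Step 7**
Reactants: 10 ethynyl cyclobutanone
Product: 11 7-acetyl-4-[(tert-butyldimethylsilyl)oxy]-7-methyl-2-methylidenebicyclo[3.1.1]heptan-6-one (configuration as in 10)
Conditions: (Ph3P)AuNTf2 (5 mol %), H2O (10 equiv), 1,4-dioxane, 60 °C
Reagents that add atoms: water, O
Why: Gold-catalysed Markovnikov hydration of the terminal alkyne should unmask the methyl ketone (future C9 and C8) under nearly neutral conditions that the cyclobutanone, the silyl ether and the methylidene group tolerate.

**Step 8**
Reactants: 11 methyl ketone; 12 2-bromo-2-methylpropanoyl bromide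
Product: 13 1-{4-[(tert-butyldimethylsilyl)oxy]-7-methyl-2-methylidene-6-oxobicyclo[3.1.1]heptan-7-yl}ethenyl 2-bromo-2-methylpropanoate (configuration as in 10)
Conditions: KN(SiMe3)2 (1.1 equiv), THF, −78 °C; then 12 (1.3 equiv), −78 → −40 °C
Reagents that add atoms: none
Why: Enol ester formation by O-acylation of the kinetic potassium enolate should be clean because the acetyl methyl group is the only enolisable position (C10 is quaternary and the cyclobutanone has only bridgehead α-carbons) and the hard, hindered acyl bromide favours attack at oxygen.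

**Step 9**
Reactants: 13 enol bromoester
Product: 14 tricyclic hydroxy enol lactone: lactone ring C5–C6(CH3)2–C7(=O)–O–C9(=CH2)–C10(CH3)–C11 fused across the cyclobutane, 5-OH syn to the C1–C3 bridge, 1-OTBS, 3-methylidene
Conditions: SmI2 (2.5 equiv), THF, −78 °C, slow addition of 13 (0.005 M); sat. aq. NH4Cl at −78 °C
Reagents that add atoms: none
Why: In this samarium-diiodide-mediated intramolecular Reformatsky reaction the samarium enolate is tied through the enol ester oxygen to the lower face of the cyclobutane and can reach the C5 carbonyl only from that face, so the new C5–C6 bond is cis to the C10 arm and the hydroxyl ends syn to the three-carbon bridge, and quenching cold should prevent acyl transfer from the activated ester to the new alkoxide.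

**Step 10**
Reactants: 14 hydroxy enol lactone
Product: 15 methyl oxalate of 14 at the C5 oxygen
Conditions: ClC(O)CO2Me (3 equiv), Et3N, DMAP (0.2 equiv), CH2Cl2, 0 → 25 °C
Reagents that add atoms: methyl chlorooxoacetate, COC(=O)C(=O)Cl
Why: Acylation of the tertiary cyclobutanol with the very reactive oxalyl half-ester chloride gives the substrate for radical deoxygenation, elimination being impossible because every β-carbon is a bridgehead or quaternary.

**Step 11**
Reactants: 15 oxalate
Product: 16 tricyclic enol lactone (as 14 but C5–H, the hydrogen syn to the C1–C3 bridge)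
Conditions: Bu3SnH (3 equiv, 0.2 M), AIBN (0.2 equiv), toluene, 110 °C
Reagents that add atoms: none
Why: In this radical deoxygenation of a tert-alkyl methyl oxalate with tin hydride the C5 radical is part of the seven-membered lactone, so C6 must stay on the lower face and the hydrogen atom is delivered to the upper face, which fixes C5, a high tin hydride concentration being used to outrun β-scission of the cyclobutane.

**Step 12**
Reactants: 16 enol lactone
Product: 18 1-[(tert-butyldimethylsilyl)oxy]-3-methylidene-longipinane-7,9-dione (tricyclic carbocycle; C4, C5, C10, C11 as in the target), via keto ester 17 (not isolated)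
Conditions: NaOMe (3 equiv), MeOH/toluene 1:4, 25 → 70 °C; then cold 1 M HCl
Reagents that add atoms: none
Why: Methoxide should cleave the acyl–oxygen bond of the activated enol lactone at C7 to give the methyl ester and the sodium enolate of the C9 methyl ketone (in equilibrium with keto ester 17); the enolate carbon C8 then attacks the ester carbonyl C7, methoxide is expelled, and deprotonation of the new 1,3-dione at C8 pulls the equilibria to the product. The closest known reaction type is the alkoxide-induced isomerisation of enol lactones to cyclic 1,3-diones, a Claisen condensation of the Dieckmann type. The one ring closed is the seven-membered carbocycle C5–C6–C7–C8–C9–C10–C11, by 7-(enolendo)-exo-trig attack of C8 on C7, the ring oxygen of the lactone being exchanged for carbon without change of ring size. No stereocentre is created (C7 and C9 leave the step as carbonyl carbons), and the cis junction at C5 and C10 cannot be lost because neither centre is acidified. The step needs regioselective enolisation and C- rather than O-acylation: C8 is the only enolisable carbon since C6 and C10 are quaternary and O1 is still a silyl ether, the cyclobutane holds the two arms cis and about 3 Å apart so that ring closure should outrun intermolecular paths, and O-acylation merely returns 16.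

**Step 13**
Reactants: 18 dione
Product: 19 (7R,9R)-1-[(tert-butyldimethylsilyl)oxy]-3-methylidene-longipinane-7,9-diol (trans-diol)
Conditions: (S)-1-methyl-3,3-diphenyltetrahydro-1H,3H-pyrrolo[1,2-c][1,3,2]oxazaborole (0.5 equiv), catecholborane (4 equiv), toluene, −40 → −20 °C; then MeOH, aq. NaOH
Reagents that add atoms: none
Why: In this twofold Corey–Bakshi–Shibata reduction the quaternary neighbour (C6 or C10) is the large and C8 the small group at each carbonyl, so the (S)-catalyst should deliver hydride to opposite faces of C7 and C9 and give the (7R,9R)-trans-diol, catalyst control being needed because both carbons lie on the local mirror plane of the tricycle, and catecholborane at low temperature should leave the methylidene group alone.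

**Step 14**
Reactants: 19 diol; 20 (E)-2-methylbut-2-enoyl chloride (tigloyl chloride)
Product: 21 7,9-bis-tiglate of 19
Conditions: 20 (4 equiv), pyridine, DMAP (1 equiv), toluene, 60 °C
Reagents that add atoms: none
Why: DMAP-catalysed acylation of the two neopentylic hydroxyls needs heat and excess acid chloride, and pyridine rather than a stronger amine is used so that the tigloyl group is not deconjugated through its ketene.

**Step 15**
Reactants: 21 silyl ether bis-tiglate
Product: 22 (7R,9R)-1-hydroxy-3-methylidene-longipinane-7,9-diyl bis[(E)-2-methylbut-2-enoate]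
Conditions: HF·pyridine, THF/pyridine, 0 → 25 °C
Reagents that add atoms: none
Why: Fluoride cleavage of the secondary silyl ether under buffered conditions should leave both enoate esters and the exocyclic alkene intact.

**Step 16**
Reactants: 22 alcohol
Product: 24 (4R,5S,7R,9R,10R,11R)-7,9-bis{[(E)-2-methylbut-2-enoyl]oxy}longipin-2-en-1-one (the target), via methylidene ketone 23 (not isolated)
Conditions: DMP [1,1,1-triacetoxy-1,1-dihydro-1,2-benziodoxol-3(1H)-one] (1.5 equiv), NaHCO3, CH2Cl2, 0 → 25 °C; aq. Na2S2O3 wash; then DBU (0.3 equiv), CH2Cl2, 25 °C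
Reagents that add atoms: none
Why: Dess–Martin oxidation gives the β,γ-unsaturated ketone, and base-mediated conjugation through the C2 dienolate should then move the exocyclic double bond into the ring to the favoured 3-methyl enone, with no stereocentre at risk because the bridgehead C11 cannot enolise.

**Compound list**

1 | (E)-3-methylpent-2-en-4-yn-1-ol | C#C/C(C)=C/CO | starting material
2 | (E)-3-methylpent-2-en-4-ynal | C#C/C(C)=C/C=O | intermediate
3 | ethyl 3-methylbut-2-enoate | CCOC(=O)C=C(C)C | starting material
4 | tert-butyl{[(1Z)-1-ethoxy-3-methylbuta-1,3-dien-1-yl]oxy}dimethylsilane | C=C(C)/C=C(/OCC)O[Si](C)(C)C(C)(C)C | intermediate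
5 | ethyl (2E,5S,6E)-5-hydroxy-3,7-dimethylnona-2,6-dien-8-ynoate | CCOC(=O)/C=C(\C)C[C@H](O)/C=C(\C)C#C | intermediate
6 | ethyl (2E,5S,6E)-5-[(tert-butyldimethylsilyl)oxy]-3,7-dimethylnona-2,6-dien-8-ynoate | CCOC(=O)/C=C(\C)C[C@H](O[Si](C)(C)C(C)(C)C)/C=C(\C)C#C | intermediate
7 | (2E,5S,6E)-5-[(tert-butyldimethylsilyl)oxy]-3,7-dimethylnona-2,6-dien-8-ynoic acid | OC(=O)/C=C(\C)C[C@H](O[Si](C)(C)C(C)(C)C)/C=C(\C)C#C | intermediate
8 | acid chloride of 7 | ClC(=O)/C=C(\C)C[C@H](O[Si](C)(C)C(C)(C)C)/C=C(\C)C#C | intermediate
9 | (5S,6E)-5-[(tert-butyldimethylsilyl)oxy]-7-methyl-3-methylidenenona-1,6-dien-8-yn-1-one (vinylketene) | O=C=CC(=C)C[C@H](O[Si](C)(C)C(C)(C)C)/C=C(\C)C#C | intermediate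
10 | 4-[(tert-butyldimethylsilyl)oxy]-7-ethynyl-7-methyl-2-methylidenebicyclo[3.1.1]heptan-6-one (OTBS on the carbonyl-bridge side, ethynyl anti to the three-carbon bridge) | C#C[C@@]1(C)[C@@H]2[C@@H](O[Si](C)(C)C(C)(C)C)CC(=C)[C@H]1C2=O | intermediate
11 | 7-acetyl-4-[(tert-butyldimethylsilyl)oxy]-7-methyl-2-methylidenebicyclo[3.1.1]heptan-6-one | CC(=O)[C@@]1(C)[C@@H]2[C@@H](O[Si](C)(C)C(C)(C)C)CC(=C)[C@H]1C2=O | intermediate
12 | 2-bromo-2-methylpropanoyl bromide | CC(C)(Br)C(=O)Br | starting material
13 | enol ester of 11 with 2-bromo-2-methylpropanoic acid | C=C(OC(=O)C(C)(C)Br)[C@@]1(C)[C@@H]2[C@@H](O[Si](C)(C)C(C)(C)C)CC(=C)[C@H]1C2=O | intermediate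
14 | tricyclic 5-hydroxy enol lactone (O in place of C8, 9-methylidene, 5-OH syn to the C1–C3 bridge) | O=C1OC(=C)[C@@]2(C)[C@@H]3[C@@H](O[Si](C)(C)C(C)(C)C)CC(=C)[C@H]2[C@]3(O)C1(C)C | intermediate
15 | methyl oxalate of 14 | O=C1OC(=C)[C@@]2(C)[C@@H]3[C@@H](O[Si](C)(C)C(C)(C)C)CC(=C)[C@H]2[C@]3(OC(=O)C(=O)OC)C1(C)C | intermediate
16 | tricyclic enol lactone (C5–H) | O=C1OC(=C)[C@@]2(C)[C@@H]3[C@@H](O[Si](C)(C)C(C)(C)C)CC(=C)[C@H]2[C@@H]3C1(C)C | intermediate
17 | keto ester (C9 methyl ketone on C10, methyl ester C7 on C6) | CC(=O)[C@@]1(C)[C@@H]2[C@@H](O[Si](C)(C)C(C)(C)C)CC(=C)[C@H]1[C@@H]2C(C)(C)C(=O)OC | intermediate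
18 | 1-[(tert-butyldimethylsilyl)oxy]-3-methylidene-longipinane-7,9-dione | O=C1CC(=O)[C@@]2(C)[C@@H]3[C@@H](O[Si](C)(C)C(C)(C)C)CC(=C)[C@H]2[C@@H]3C1(C)C | intermediate
19 | (7R,9R)-1-[(tert-butyldimethylsilyl)oxy]-3-methylidene-longipinane-7,9-diol | O[C@@H]1C[C@@H](O)[C@@]2(C)[C@@H]3[C@@H](O[Si](C)(C)C(C)(C)C)CC(=C)[C@H]2[C@@H]3C1(C)C | intermediate
20 | (E)-2-methylbut-2-enoyl chloride | C/C=C(\C)C(=O)Cl | starting material
21 | 7,9-bis-tiglate of 19 | C/C=C(\C)C(=O)O[C@@H]1C[C@@H](OC(=O)/C(C)=C/C)[C@@]2(C)[C@@H]3[C@@H](O[Si](C)(C)C(C)(C)C)CC(=C)[C@H]2[C@@H]3C1(C)C | intermediate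
22 | 1-hydroxy-3-methylidene-longipinane-7,9-diyl bis-tiglate | C/C=C(\C)C(=O)O[C@@H]1C[C@@H](OC(=O)/C(C)=C/C)[C@@]2(C)[C@@H]3[C@@H](O)CC(=C)[C@H]2[C@@H]3C1(C)C | intermediate
23 | 3-methylidene-1-oxo-longipinane-7,9-diyl bis-tiglate (β,γ-unsaturated ketone) | C/C=C(\C)C(=O)O[C@@H]1C[C@@H](OC(=O)/C(C)=C/C)[C@@]2(C)[C@@H]3C(=O)CC(=C)[C@H]2[C@@H]3C1(C)C | intermediate
24 | (4R,5S,7R,9R,10R,11R)-7,9-bis{[(E)-2-methylbut-2-enoyl]oxy}longipin-2-en-1-one | C/C=C(\C)C(=O)O[C@@H]1C[C@@H](OC(=O)/C(C)=C/C)[C@@]2(C)[C@@H]3C(=O)C=C(C)[C@H]2[C@@H]3C1(C)C | target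

**Step count and risks**

Total: 16 steps. Longest linear sequence: 15 steps (1 → 24; step 2 is a one-step side branch).

Steps most likely to fail:

1. Step 6. The alkene is part of a conjugated enyne and is inductively deactivated by the sp carbon, so ketene dimerisation and oligomerisation may outrun the cycloaddition, and the facial bias may erode at 110 °C. Fallback with an sp3 oxygenated arm in place of the alkyne, setting out from 4 and returning at 11: 4 is added under the conditions of step 3 to commercial 3-methylbut-2-enal to give ethyl (2E,5S)-5-hydroxy-3,7-dimethylocta-2,6-dienoate F1. Silylation gives TBS ether F2, and SeO2/t-BuOOH oxidises the (E)-methyl group to allylic alcohol F3. 4-Methoxybenzyl trichloroacetimidate with La(OTf)3 gives PMB ether F4, and LiOH gives acid F5. The procedure of step 6 then leads through acid chloride F6 and vinylketene F7 to cyclobutanone F8, with the PMB-oxymethyl group anti to the three-carbon bridge. DDQ frees primary alcohol F9, and TEMPO/PhI(OAc)2 followed by NaClO2 gives carboxylic acid F10. The chloroenamine of step 6 converts it to acid chloride F11, and Me2CuLi at −78 °C gives methyl ketone 11 without touching the cyclobutanone.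

2. Step 10. Acylation of the crowded tertiary cyclobutanol may stall, and under forcing DMAP conditions acyl transfer from the activated enol lactone may intervene. Fallback setting out from 14 and returning at 16: the alcohol is deprotonated with NaN(SiMe3)2 at −78 °C, where the alkoxide should not yet attack the lactone, and is captured by the small linear electrophile CS2 and then MeI to give S-methyl xanthate F12. Barton–McCombie reduction (Bu3SnH, AIBN, toluene, 110 °C) then gives 16 with the same tether-enforced hydrogen delivery.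

3. Step 13. The dione may be consumed as an unreactive enol boron chelate, or the catalyst may fail to override the ring conformation at one carbonyl, which would give cis-diol or the wrong trans-diol; hydroboration of the methylidene group may compete. Fallback replacing catalyst control by diastereomer separation and 1,3-relay, setting out from 16 and returning at 19: iBu2AlH (1 equiv, −78 → 0 °C) reduces the enol lactone to an aluminium hemiacetal, which should collapse to the C7 aldehyde and the aluminium enolate of the C9 ketone. Their aldol ring closure should give the two C7-epimeric β-hydroxy ketones, (7R)-hydroxy ketone F13 and (7S)-hydroxy ketone F14. After chromatographic separation, F13 is reduced with Me4NBH(OAc)3 in MeCN/AcOH at −20 °C (Evans–Saksena reduction, intramolecular hydride delivery, 1,3-anti) to 19. F14 is recycled by base-mediated retro-aldol/aldol equilibration.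

**Further compounds**

F1 | step 6 | ethyl (2E,5S)-5-hydroxy-3,7-dimethylocta-2,6-dienoate | CCOC(=O)/C=C(\C)C[C@H](O)C=C(C)C
F2 | step 6 | ethyl (2E,5S)-5-[(tert-butyldimethylsilyl)oxy]-3,7-dimethylocta-2,6-dienoate | CCOC(=O)/C=C(\C)C[C@H](O[Si](C)(C)C(C)(C)C)C=C(C)C
F3 | step 6 | ethyl (2E,5S,6E)-5-[(tert-butyldimethylsilyl)oxy]-8-hydroxy-3,7-dimethylocta-2,6-dienoate | CCOC(=O)/C=C(\C)C[C@H](O[Si](C)(C)C(C)(C)C)/C=C(\C)CO
F4 | step 6 | ethyl (2E,5S,6E)-5-[(tert-butyldimethylsilyl)oxy]-8-[(4-methoxyphenyl)methoxy]-3,7-dimethylocta-2,6-dienoate | CCOC(=O)/C=C(\C)C[C@H](O[Si](C)(C)C(C)(C)C)/C=C(\C)COCc1ccc(OC)cc1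
F5 | step 6 | (2E,5S,6E)-5-[(tert-butyldimethylsilyl)oxy]-8-[(4-methoxyphenyl)methoxy]-3,7-dimethylocta-2,6-dienoic acid | OC(=O)/C=C(\C)C[C@H](O[Si](C)(C)C(C)(C)C)/C=C(\C)COCc1ccc(OC)cc1
F6 | step 6 | acid chloride of F5 | ClC(=O)/C=C(\C)C[C@H](O[Si](C)(C)C(C)(C)C)/C=C(\C)COCc1ccc(OC)cc1
F7 | step 6 | vinylketene from F6 | O=C=CC(=C)C[C@H](O[Si](C)(C)C(C)(C)C)/C=C(\C)COCc1ccc(OC)cc1
F8 | step 6 | 4-[(tert-butyldimethylsilyl)oxy]-7-{[(4-methoxyphenyl)methoxy]methyl}-7-methyl-2-methylidenebicyclo[3.1.1]heptan-6-one | COc1ccc(COC[C@@]2(C)[C@@H]3[C@@H](O[Si](C)(C)C(C)(C)C)CC(=C)[C@H]2C3=O)cc1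
F9 | step 6 | 4-[(tert-butyldimethylsilyl)oxy]-7-(hydroxymethyl)-7-methyl-2-methylidenebicyclo[3.1.1]heptan-6-one | OC[C@@]1(C)[C@@H]2[C@@H](O[Si](C)(C)C(C)(C)C)CC(=C)[C@H]1C2=O
F10 | step 6 | 4-[(tert-butyldimethylsilyl)oxy]-7-methyl-2-methylidene-6-oxobicyclo[3.1.1]heptane-7-carboxylic acid | OC(=O)[C@@]1(C)[C@@H]2[C@@H](O[Si](C)(C)C(C)(C)C)CC(=C)[C@H]1C2=O
F11 | step 6 | acid chloride of F10 | ClC(=O)[C@@]1(C)[C@@H]2[C@@H](O[Si](C)(C)C(C)(C)C)CC(=C)[C@H]1C2=O
F12 | step 10 | S-methyl xanthate of 14 at the C5 oxygen | O=C1OC(=C)[C@@]2(C)[C@@H]3[C@@H](O[Si](C)(C)C(C)(C)C)CC(=C)[C@H]2[C@]3(OC(=S)SC)C1(C)C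
F13 | step 13 | (7R)-1-[(tert-butyldimethylsilyl)oxy]-7-hydroxy-3-methylidene-longipinan-9-one | O[C@@H]1CC(=O)[C@@]2(C)[C@@H]3[C@@H](O[Si](C)(C)C(C)(C)C)CC(=C)[C@H]2[C@@H]3C1(C)C
F14 | step 13 | (7S)-1-[(tert-butyldimethylsilyl)oxy]-7-hydroxy-3-methylidene-longipinan-9-one | O[C@H]1CC(=O)[C@@]2(C)[C@@H]3[C@@H](O[Si](C)(C)C(C)(C)C)CC(=C)[C@H]2[C@@H]3C1(C)C
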